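**Strategy.** The target is cut on both sides of the ester carbonyl C1. Its neighbours are C2 of the E-configured C2=C3 double bond and the oxygen on glycerol carbon G2, so C1 itself can arrive last as carbon monoxide. One palladium-catalysed carbonylative esterification forges the C2–C1 and C1–O(G2) bonds. It joins an E-alkenyl iodide, which carries cyclohexene ring A with its inert tetrasubstituted double bond, to a glycerol whose only free hydroxyl is the secondary one at G2; O1 is acetylated and O3 silylated. The iodide geometry, fixed by syn-carbometalation of a terminal alkyne, is transferred unchanged. The stereocentre G2 comes from (S)-solketal. Fluoride then unmasks O3.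

Key step: step 6

Remark on the chemistry: G2 of the target is S (a 1-O-acetyl-2-O-acyl-sn-glycerol); it maps onto (S)-solketal when the free hydroxyl becomes O3 and the acetonide oxygens become O1 and O2, so no bond at G2 is ever broken, and O3 is blocked with the acid-stable, non-migrating tert-butyldiphenylsilyl group before the acetyl group is introduced, so an acetyl shift cannot racemise G2.

**Step 1**
Reactants: 1 dihydro-β-ionone [4-(2,6,6-trimethylcyclohex-1-en-1-yl)butan-2-one]
Product: 3 2-(but-3-yn-1-yl)-1,3,3-trimethylcyclohex-1-ene, via enol diethyl phosphate 2 (not isolated)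
Conditions: LiN(i-Pr)2 (1.1 equiv), THF, −78 °C; ClP(O)(OEt)2, −78 °C → rt; then LiN(i-Pr)2 (2.3 equiv), THF, −78 °C → rt; aq. NH4Cl
Reagents that add atoms: diethyl chlorophosphate, CCOP(=O)(Cl)OCC (its phosphoryl group is held only by 2 and leaves again on the way to 3)
Why: Kinetic deprotonation of the methyl group by the hindered amide and O-phosphorylation should give the terminal enol phosphate, from which excess amide removes the vinylic hydrogen and expels diethyl phosphate (enol phosphate β-elimination route from methyl ketones to terminal alkynes), the lithium acetylide formed driving the elimination.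

**Step 2**
Reactants: 3 2-(but-3-yn-1-yl)-1,3,3-trimethylcyclohex-1-ene
Product: 5 (E)-1-iodo-2-methyl-4-(2,6,6-trimethylcyclohex-1-en-1-yl)but-1-ene, via alkenyldimethylalane 4 (not isolated)
Conditions: Me3Al (2 equiv), Cp2ZrCl2 (0.25 equiv), ClCH2CH2Cl, 0 °C → rt; then I2, THF, −30 → 0 °C
Reagents that add atoms: trimethylaluminium, C[Al](C)C; iodine, II
Why: Cp2ZrCl2-catalysed carboalumination (Negishi carboalumination) adds methyl and aluminium syn across the terminal alkyne with aluminium on the terminal carbon, and iodinolysis of the C–Al bond proceeds with retention, so the E-iodide should result while the hindered ring alkene stays untouched.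

**Step 3**
Reactants: 6 (S)-solketal [(4S)-2,2-dimethyl-1,3-dioxolane-4-methanol]
Product: 7 (4R)-4-{[(tert-butyldiphenylsilyl)oxy]methyl}-2,2-dimethyl-1,3-dioxolane
Conditions: t-BuPh2SiCl (1.1 equiv), imidazole (2 equiv), DMF, 0 °C → rt
Reagents that add atoms: tert-butyl(chloro)diphenylsilane, CC(C)(C)[Si](Cl)(c1ccccc1)c1ccccc1
Why: Imidazole-promoted silyl ether formation at the only hydroxyl installs the bulky, acid-stable group on the future O3 without touching the stereocentre (the descriptor changes from S to R only because the priorities change).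

**Step 4**
Reactants: 7 (4R)-4-{[(tert-butyldiphenylsilyl)oxy]methyl}-2,2-dimethyl-1,3-dioxolane
Product: 8 (2R)-3-[(tert-butyldiphenylsilyl)oxy]propane-1,2-diol (3-O-tert-butyldiphenylsilyl-sn-glycerol)
Conditions: AcOH/H2O (4:1), 45 °C
Reagents that add atoms: none
Why: Acid-catalysed hydrolysis of the isopropylidene acetal is fast under conditions that a primary tert-butyldiphenylsilyl ether tolerates, and no bond to the stereocentre is broken.

**Step 5**
Reactants: 8 (2R)-3-[(tert-butyldiphenylsilyl)oxy]propane-1,2-diol
Product: 9 (2R)-3-[(tert-butyldiphenylsilyl)oxy]-2-hydroxypropyl acetate (1-O-acetyl-3-O-tert-butyldiphenylsilyl-sn-glycerol)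
Conditions: AcCl (1.05 equiv), 2,4,6-collidine (2 equiv), CH2Cl2, −78 °C
Reagents that add atoms: acetyl chloride, CC(=O)Cl
Why: At −78 °C acetyl chloride with the weak, hindered base 2,4,6-collidine acylates the primary hydroxyl much faster than the secondary one (kinetically selective O-acylation of a 1,2-diol), and the base is too weak to cause acetyl or silyl migration.

**Step 6**
Reactants: 5 (E)-1-iodo-2-methyl-4-(2,6,6-trimethylcyclohex-1-en-1-yl)but-1-ene; 9 (2R)-3-[(tert-butyldiphenylsilyl)oxy]-2-hydroxypropyl acetate; 10 carbon monoxide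
Product: 11 (2R)-1-(acetyloxy)-3-[(tert-butyldiphenylsilyl)oxy]propan-2-yl (2E)-3-methyl-5-(2,6,6-trimethylcyclohex-1-en-1-yl)pent-2-enoate
Conditions: CO (1 atm), Pd(OAc)2 (5 mol%), PPh3 (12 mol%), i-Pr2NEt (2 equiv), DMAP (0.2 equiv), THF, 50 °C; 5 in slight excess
Reagents that add atoms: carbon monoxide (compound 10), [C-]#[O+]
Why: Zerovalent palladium, formed in the flask from Pd(OAc)2 and PPh3, inserts into the C–I bond of 5 with retention, CO inserts to give an acylpalladium iodide, and the G2 hydroxyl of 9 (helped by DMAP as acyl-transfer catalyst and i-Pr2NEt as proton sink) cleaves it to the ester and returns zerovalent palladium. The closest known reaction type is the palladium-catalysed alkoxycarbonylation of alkenyl halides (Heck carbonylation). No ring is closed and no stereocentre is created; G2 keeps its configuration because only its O–H bond reacts. The step needs retention of the E geometry, which the stereospecific oxidative addition and migratory insertion pass on from the geometrically defined iodide, and acylation at O2 alone, which is secured because O1 carries the acetyl and O3 the silyl group. The tetrasubstituted C=C of ring A is too hindered to insert, and the acyl group on C2 lies trans to the tether on C3, so it cannot reach that alkene. The weak hindered amine at 50 °C should leave the acetyl group on O1.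

**Step 7**
Reactants: 11 (2R)-1-(acetyloxy)-3-[(tert-butyldiphenylsilyl)oxy]propan-2-yl (2E)-3-methyl-5-(2,6,6-trimethylcyclohex-1-en-1-yl)pent-2-enoate
Product: 12 (2S)-1-(acetyloxy)-3-hydroxypropan-2-yl (2E)-3-methyl-5-(2,6,6-trimethylcyclohex-1-en-1-yl)pent-2-enoate
Conditions: HF·pyridine, pyridine, THF, 0 °C → rt; pH 7 phosphate buffer work-up
Reagents that add atoms: none
Why: Fluoride-mediated desilylation cleaves the Si–O bond under pyridine-buffered, weakly acidic conditions in which neither ester should shift to the freed O3 hydroxyl, and G2 is untouched (the descriptor returns to S only through the priority change).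

**Compound list**
1 | dihydro-β-ionone, 4-(2,6,6-trimethylcyclohex-1-en-1-yl)butan-2-one | CC(=O)CCC1=C(C)CCCC1(C)C | starting material
2 | diethyl 4-(2,6,6-trimethylcyclohex-1-en-1-yl)but-1-en-2-yl phosphate | C=C(CCC1=C(C)CCCC1(C)C)OP(=O)(OCC)OCC | intermediate
3 | 2-(but-3-yn-1-yl)-1,3,3-trimethylcyclohex-1-ene | C#CCCC1=C(C)CCCC1(C)C | intermediate
4 | dimethyl[(1E)-2-methyl-4-(2,6,6-trimethylcyclohex-1-en-1-yl)but-1-en-1-yl]alumane | C[Al](C)/C=C(\C)CCC1=C(C)CCCC1(C)C | intermediate
5 | (E)-1-iodo-2-methyl-4-(2,6,6-trimethylcyclohex-1-en-1-yl)but-1-ene | I/C=C(\C)CCC1=C(C)CCCC1(C)C | intermediate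
6 | (S)-solketal, (4S)-2,2-dimethyl-1,3-dioxolane-4-methanol | CC1(C)OC[C@H](CO)O1 | starting material
7 | (4R)-4-{[(tert-butyldiphenylsilyl)oxy]methyl}-2,2-dimethyl-1,3-dioxolane | CC1(C)OC[C@H](CO[Si](c2ccccc2)(c2ccccc2)C(C)(C)C)O1 | intermediate
8 | (2R)-3-[(tert-butyldiphenylsilyl)oxy]propane-1,2-diol | OC[C@H](CO[Si](c1ccccc1)(c1ccccc1)C(C)(C)C)O | intermediate
9 | (2R)-3-[(tert-butyldiphenylsilyl)oxy]-2-hydroxypropyl acetate | CC(=O)OC[C@H](CO[Si](c1ccccc1)(c1ccccc1)C(C)(C)C)O | intermediate
10 | carbon monoxide | [C-]#[O+] | starting material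
11 | (2R)-1-(acetyloxy)-3-[(tert-butyldiphenylsilyl)oxy]propan-2-yl (2E)-3-methyl-5-(2,6,6-trimethylcyclohex-1-en-1-yl)pent-2-enoate | CC(=O)OC[C@H](CO[Si](c1ccccc1)(c1ccccc1)C(C)(C)C)OC(=O)/C=C(\C)CCC1=C(C)CCCC1(C)C | intermediate
12 | (2S)-1-(acetyloxy)-3-hydroxypropan-2-yl (2E)-3-methyl-5-(2,6,6-trimethylcyclohex-1-en-1-yl)pent-2-enoate | CC(=O)OC[C@H](CO)OC(=O)/C=C(\C)CCC1=C(C)CCCC1(C)C | target

**Step count**
Total step count: 7. Longest linear sequence: 5 steps (6 → 7 → 8 → 9 → 11 → 12, steps 3 to 7); the iodide branch (steps 1 and 2) joins at step 6.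

**Steps most likely to fail**

Step 6. The acylpalladium intermediate may be captured too slowly by the hindered secondary hydroxyl. Reduction of the organopalladium species could then compete, as could an acetyl shift from O1 to O2 followed by acylation at the primary oxygen, or γ-deprotonation of the activated acyl group with loss of conjugation or of the E geometry. Fallback: the two bonds would be formed separately. Iodide 5 would undergo iodine–lithium exchange (t-BuLi, Et2O, −78 °C) and carboxylation with CO2, both with retention, to give (E)-3-methyl-5-(2,6,6-trimethylcyclohex-1-en-1-yl)pent-2-enoic acid F1. This acid would be joined to alcohol 9 by Shiina esterification (2-methyl-6-nitrobenzoic anhydride, Et3N, DMAP, CH2Cl2, rt), coming back to the route at 11.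

Step 7. Silyl cleavage may be sluggish, and during the long exposure to fluoride or on chromatography the enoyl group may shift from O2 to the freed O3, or the acetyl group may shift. Fallback: O3 would carry an oxidatively cleavable ether instead. (S)-Solketal 6 would be converted with NaH and 4-methoxybenzyl chloride (Bu4NI cat., THF/DMF) into its 4-methoxybenzyl ether F2 and hydrolysed with aqueous AcOH to 3-O-(4-methoxybenzyl)-sn-glycerol F3. Acetylation at O1 as in step 5 would give the monoacetate F4, and coupling with 5 and 10 as in step 6 would give the 4-methoxybenzyl ether of the target F5. The ether would be cleaved with DDQ in CH2Cl2/pH 7 buffer at 0 °C, returning to the route at 12.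

Step 5. Discrimination between O1 and O2 may be incomplete, giving diacetate or secondary acetate, and the acetyl group may shift during purification. Fallback: diol 8 would be heated with Bu2SnO in toluene with azeotropic removal of water to give the dibutylstannylene acetal F6. Its more nucleophilic primary tin alkoxide would be acetylated by AcCl in CH2Cl2 at 0 °C, and aqueous work-up returns to the route at 9.

**Further compounds**
F1 | step 6 | (E)-3-methyl-5-(2,6,6-trimethylcyclohex-1-en-1-yl)pent-2-enoic acid | OC(=O)/C=C(\C)CCC1=C(C)CCCC1(C)C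
F2 | step 7 | (4S)-4-{[(4-methoxybenzyl)oxy]methyl}-2,2-dimethyl-1,3-dioxolane | CC1(C)OC[C@H](COCc2ccc(OC)cc2)O1
F3 | step 7 | (2R)-3-[(4-methoxybenzyl)oxy]propane-1,2-diol | OC[C@H](COCc1ccc(OC)cc1)O
F4 | step 7 | (2S)-2-hydroxy-3-[(4-methoxybenzyl)oxy]propyl acetate | CC(=O)OC[C@H](COCc1ccc(OC)cc1)O
F5 | step 7 | (2S)-1-(acetyloxy)-3-[(4-methoxybenzyl)oxy]propan-2-yl (2E)-3-methyl-5-(2,6,6-trimethylcyclohex-1-en-1-yl)pent-2-enoate | CC(=O)OC[C@H](COCc1ccc(OC)cc1)OC(=O)/C=C(\C)CCC1=C(C)CCCC1(C)C
F6 | step 5 | (4S)-2,2-dibutyl-4-{[(tert-butyldiphenylsilyl)oxy]methyl}-1,3,2-dioxastannolane | CCCC[Sn]1(CCCC)OC[C@H](CO[Si](c2ccccc2)(c2ccccc2)C(C)(C)C)O1
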